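**Plan**
1. Cuts: the two ester C–O bonds (acyl on O–C3, acetyl on O–C4), then C7–C8 of ring B, then C4–C15, C9–C10 and C5–C6. This leads back to 3-methylcyclohex-2-enone, prenyl bromide, an acetamide acetal and formaldehyde.
2. Enabling feature: ring B has the C8 ketone next to the C7=C11 isopropylidene group (pulegone pattern). Shifting the alkene to C11=C12 and reducing C8 gives a homoallylic alcohol, which is the ene adduct of a C8 aldehyde (held on C10 through C9) and a prenyl group (C6–C7=C11 on C5).
3. Forward order: ring A is bought. C5–C6 comes from enone α-alkylation, C9–C10 from an Eschenmoser–Claisen shift, and ring B from the carbonyl-ene closure. Ring A is then oxidised at C3, given C15, reduced, hydroxylated and acylated twice. Ring B is taken to the enone last.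
4. Stereochemistry: C10 comes from a CBS reduction relayed by the suprafacial [3,3] shift. C5 stays sp2 through the ring closure, because a 4-oxo-10-methyldecalin has no dependable cis/trans bias, and is set trans by Li/NH3. C4 (α-face Rubottom oxidation) and C3 (axial hydride) are steered by the axial C10 methyl group. The side-chain centre is bought, and C7 and C8 are transient.

Key step: step 5

Assumption: eudesmane numbering is used for all compounds (ring A = C1–C5, C10; ring B = C5–C10; C14 = methyl on C10; C15 = methyl on C4), β is the face of the C10 methyl group, and (R)-2-methylbutanoic acid is taken as a purchasable single enantiomer.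

**Step 1**
Reactants: 1 3-methylcyclohex-2-en-1-one; 2 prenyl bromide (1-bromo-3-methylbut-2-ene)
Product: 3 3-methyl-2-(3-methylbut-2-en-1-yl)cyclohex-2-en-1-one
Conditions: KOtBu (1.0 equiv), t-BuOH, 25 °C, slow addition of 2
Reagents that add atoms: prenyl bromide 2, CC(C)=CCBr
Why: Thermodynamic dienolate alkylation, in which reversible γ-deprotonation of the β-methyl enone gives the extended enolate, the allylic bromide attacks its α-carbon (C5), and the product returns to conjugation under the same base, with no stereocentre formed.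

**Step 2**
Reactants: 3 3-methyl-2-(3-methylbut-2-en-1-yl)cyclohex-2-en-1-one
Product: 4 (1R)-3-methyl-2-(3-methylbut-2-en-1-yl)cyclohex-2-en-1-ol (C4–OH on the α face)
Conditions: (S)-5,5-diphenyl-2-methyl-3,4-propano-1,3,2-oxazaborolidine (0.15 equiv), catecholborane, toluene, −78 °C; aq. NaOH work-up
Reagents that add atoms: none
Why: Corey–Bakshi–Shibata reduction, in which the fully substituted alkene arm (C5) acts as the large group and the C3 methylene as the small one, so the (S)-catalyst should give the (R)-alcohol, while catecholborane leaves both alkenes alone at this temperature.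

**Step 3**
Reactants: 4 (1R)-3-methyl-2-(3-methylbut-2-en-1-yl)cyclohex-2-en-1-ol; 5 N,N-dimethylacetamide dimethyl acetal
Product: 7 2-[(1R)-1-methyl-2-(3-methylbut-2-en-1-yl)cyclohex-2-en-1-yl]-N,N-dimethylacetamide, via ketene N,O-acetal 6 (not isolated)
Conditions: 5 (5 equiv), xylenes, 140 °C, MeOH distilled off
Reagents that add atoms: N,N-dimethylacetamide dimethyl acetal 5, CC(OC)(OC)N(C)C
Why: Eschenmoser–Claisen rearrangement, in which acetal exchange and loss of methanol give the ketene N,O-acetal, and its suprafacial [3,3] shift under neutral conditions forms C9–C10 on the α face that carried the C4–O bond, leaving the C10 methyl β and the new alkene at C4=C5.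

**Step 4**
Reactants: 7 2-[(1R)-1-methyl-2-(3-methylbut-2-en-1-yl)cyclohex-2-en-1-yl]-N,N-dimethylacetamide
Product: 8 2-[(1R)-1-methyl-2-(3-methylbut-2-en-1-yl)cyclohex-2-en-1-yl]acetaldehyde
Conditions: Cp2Zr(H)Cl (1.6 equiv), THF, 23 °C, 20 min; H2O, silica gel
Reagents that add atoms: none
Why: Partial reduction of a tertiary amide by hydrozirconation of its C=O bond, where the zirconated hemiaminal holds until work-up and then collapses to the aldehyde, and the two trisubstituted alkenes react far more slowly than the amide.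

**Step 5**
Reactants: 8 2-[(1R)-1-methyl-2-(3-methylbut-2-en-1-yl)cyclohex-2-en-1-yl]acetaldehyde
Product: 9 15-nor-eudesma-4,11-dien-8α-ol (7β-isopropenyl; 10β-methyl; both ring B substituents equatorial)
Conditions: Me2AlCl (1.2 equiv), CH2Cl2, −78 to −40 °C; then H2O
Reagents that add atoms: none
Why: Me2AlCl binds the only Lewis-basic site, the C8 aldehyde oxygen, C7 of the prenyl alkene attacks C8 while a hydrogen of a C11 methyl group passes to oxygen in a six-membered array, and the aluminium alkoxide loses methane, which removes the proton that could start cationic side reactions. The closest known reaction is the type 1 intramolecular carbonyl-ene cyclisation of citronellal to isopulegol, which has the same spacing of aldehyde and trisubstituted alkene. Ring B closes in a 6-exo mode with respect to C7=C11 through a chair in which the C10 methyl group is axial. At C8 the complexed oxygen takes the equatorial α position because the axial one would meet the axial C10 methyl group, at C7 the isopropenyl group ends equatorial (β) and trans to oxygen as the concerted hydrogen transfer requires, and both centres are erased later, so a minor isomer does no harm. The step needs site selectivity between two alkenes, and this is secured because attack by C4=C5 would be a 4-exo or 5-endo closure to a strained bridged ring, so only the prenyl group can reach C8. Ring A carries no ketone, so there is no enol for an aldol reaction and no epimerisable centre.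

**Step 6**
Reactants: 9 15-nor-eudesma-4,11-dien-8α-ol
Product: 10 8α-(tert-butyldimethylsilyloxy)-15-nor-eudesma-4,11-diene
Conditions: t-BuMe2SiCl, imidazole, DMF, 23 °C
Reagents that add atoms: tert-butyldimethylsilyl chloride, CC(C)(C)[Si](C)(C)Cl
Why: Standard silylation of a secondary alcohol, needed because the C8 oxygen has to pass through a chromium oxidation and a dissolving-metal reduction, with all stereocentres untouched.

**Step 7**
Reactants: 10 8α-(tert-butyldimethylsilyloxy)-15-nor-eudesma-4,11-diene
Product: 11 8α-(tert-butyldimethylsilyloxy)-15-nor-eudesma-4,11-dien-3-one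
Conditions: CrO3, 3,5-dimethylpyrazole, CH2Cl2, −20 °C
Reagents that add atoms: chromium trioxide, O=[Cr](=O)=O
Why: Allylic oxidation by the CrO3–3,5-dimethylpyrazole complex, in which the C3 methylene next to the unsubstituted alkene carbon C4 is open while C6 is flanked by substituted C7, and 10-methyloctalins bearing an isopropenyl group are a known substrate class for this conversion into the conjugated enone with the 1,1-disubstituted alkene kept.

**Step 8**
Reactants: 11 8α-(tert-butyldimethylsilyloxy)-15-nor-eudesma-4,11-dien-3-one; 12 formaldehyde; 13 thiophenol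
Product: 14 8α-(tert-butyldimethylsilyloxy)-15-(phenylsulfanyl)eudesma-4,11-dien-3-one
Conditions: 37% aq. CH2O, PhSH, Et3N, EtOH, reflux
Reagents that add atoms: formaldehyde 12, C=O; thiophenol 13, Sc1ccccc1
Why: Kirk–Petrow thiomethylation, in which the dienol of the enone adds to formaldehyde at C4 under mild amine base, water is lost and thiophenol caps the methylene ketone, so exactly one carbon (C15) is placed on C4 and a second alkylation cannot follow.

**Step 9**
Reactants: 14 8α-(tert-butyldimethylsilyloxy)-15-(phenylsulfanyl)eudesma-4,11-dien-3-one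
Product: 16 8α-(tert-butyldimethylsilyloxy)-3-(trimethylsilyloxy)-5αH-eudesma-3,11-diene, via lithium enolate 15 (not isolated)
Conditions: Li (excess), NH3(l), THF, t-BuOH (2 equiv), −78 to −33 °C; isoprene; NH3 evaporated; Me3SiCl, Et3N, THF, 0 °C
Reagents that add atoms: chlorotrimethylsilane, C[Si](C)(C)Cl
Why: Dissolving-metal enone reduction with regiospecific enolate trapping, in which axial protonation of the β-carbon C5 gives the trans-decalin (5α-H, anti to the C10 methyl), the enolate expels thiophenolate, and the 4-methylene ketone so formed is reduced again, so the C3–C4 enolate bearing the C15 methyl group forms on one side only and is fixed as its silyl ether, while the isolated alkene and the silyl ether at C8 do not react.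

**Step 10**
Reactants: 16 8α-(tert-butyldimethylsilyloxy)-3-(trimethylsilyloxy)-5αH-eudesma-3,11-diene
Product: 19 8α-(tert-butyldimethylsilyloxy)-4α-hydroxy-5αH-eudesm-11-en-3-one, via silyloxy epoxide 17 (not isolated), via silyloxy ketone 18 (not isolated)
Conditions: mCPBA (1.05 equiv), NaHCO3, CH2Cl2, −20 °C; then 1 M HCl, THF, 0 °C
Reagents that add atoms: 3-chloroperbenzoic acid, OOC(=O)c1cccc(Cl)c1
Why: Rubottom oxidation, in which the electron-rich tetrasubstituted enol ether should react far faster than the 1,1-disubstituted alkene, the peracid comes from the α face because the axial C10 methyl group covers the β face, and silyl migration followed by mild acid gives the 4α-hydroxy-4β-methyl ketone.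

**Step 11**
Reactants: 19 8α-(tert-butyldimethylsilyloxy)-4α-hydroxy-5αH-eudesm-11-en-3-one
Product: 20 8α-(tert-butyldimethylsilyloxy)-5αH-eudesm-11-ene-3β,4α-diol
Conditions: NaBH4, MeOH, 0 °C
Reagents that add atoms: none
Why: Borohydride reduction of a hindered cyclohexanone, in which the small hydride attacks C3 axially from the α face, away from the axial 4β- and 10β-methyl groups as in 4,4-disubstituted 3-oxodecalins, giving the equatorial 3β-alcohol trans to the 4α-hydroxyl with no other carbonyl group present to compete.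

**Step 12**
Reactants: 20 8α-(tert-butyldimethylsilyloxy)-5αH-eudesm-11-ene-3β,4α-diol; 21 (R)-2-methylbutanoic acid
Product: 22 8α-(tert-butyldimethylsilyloxy)-4α-hydroxy-5αH-eudesm-11-en-3β-yl (2R)-2-methylbutanoate
Conditions: N,N'-dicyclohexylcarbodiimide, 4-dimethylaminopyridine (0.1 equiv), CH2Cl2, 0 °C
Reagents that add atoms: (R)-2-methylbutanoic acid 21, CC[C@@H](C)C(O)=O
Why: Steglich esterification, in which only the secondary equatorial 3β-hydroxyl is acylated under these mild conditions, the α-centre of the acid is kept at low temperature, and material from the minor enantiomer of step 2 becomes a separable diastereomer.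

**Step 13**
Reactants: 22 8α-(tert-butyldimethylsilyloxy)-4α-hydroxy-5αH-eudesm-11-en-3β-yl (2R)-2-methylbutanoate; 23 acetic anhydride
Product: 24 4α-acetoxy-8α-(tert-butyldimethylsilyloxy)-5αH-eudesm-11-en-3β-yl (2R)-2-methylbutanoate
Conditions: Ac2O (excess), 4-dimethylaminopyridine (1 equiv), Et3N, CH2Cl2, 40 °C
Reagents that add atoms: acetic anhydride 23, CC(=O)OC(C)=O
Why: Nucleophile-catalysed acetylation of a tertiary alcohol with excess anhydride and gentle heating, feasible because the hydroxyl is equatorial, and without effect on C4 because only the O–H bond reacts.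

**Step 14**
Reactants: 24 4α-acetoxy-8α-(tert-butyldimethylsilyloxy)-5αH-eudesm-11-en-3β-yl (2R)-2-methylbutanoate
Product: 25 4α-acetoxy-8α-hydroxy-5αH-eudesm-11-en-3β-yl (2R)-2-methylbutanoate
Conditions: HF·pyridine, pyridine, THF, 0 to 23 °C
Reagents that add atoms: none
Why: Fluoride cleavage of the silyl ether under buffered, weakly acidic conditions, which spare both esters and exclude base-induced acyl migration.

**Step 15**
Reactants: 25 4α-acetoxy-8α-hydroxy-5αH-eudesm-11-en-3β-yl (2R)-2-methylbutanoate
Product: 26 4α-acetoxy-8-oxo-5αH,7αH-eudesm-11-en-3β-yl (2R)-2-methylbutanoate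
Conditions: Dess–Martin periodinane, NaHCO3, CH2Cl2, 0 to 23 °C
Reagents that add atoms: none
Why: Dess–Martin oxidation under buffered neutral conditions turns the secondary alcohol into the ketone without touching the esters or the alkene.

**Step 16**
Reactants: 26 4α-acetoxy-8-oxo-5αH,7αH-eudesm-11-en-3β-yl (2R)-2-methylbutanoate
Product: 27 4α-acetoxy-8-oxo-5αH-eudesm-7(11)-en-3β-yl (2R)-2-methylbutanoate (CNP0111007.1)
Conditions: 1,8-diazabicyclo[5.4.0]undec-7-ene (0.2 equiv), CH2Cl2, 23 °C
Reagents that add atoms: none
Why: Base-catalysed conjugation of a β,γ-unsaturated ketone (the isopulegone-to-pulegone change), in which deprotonation at C7 and reprotonation at C12 move the alkene to C7=C11, the amidine is too weak to attack the esters or the ester α-centre, and C5 is not acidified by the C8 ketone, so no stereocentre of the target is at risk.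

**Compound list**
1 | 3-methylcyclohex-2-en-1-one | CC1=CC(=O)CCC1 | starting material
2 | prenyl bromide | CC(C)=CCBr | starting material
3 | 3-methyl-2-(3-methylbut-2-en-1-yl)cyclohex-2-en-1-one | O=C1CCCC(C)=C1CC=C(C)C | intermediate
4 | (1R)-3-methyl-2-(3-methylbut-2-en-1-yl)cyclohex-2-en-1-ol | O[C@@H]1CCCC(C)=C1CC=C(C)C | intermediate
5 | N,N-dimethylacetamide dimethyl acetal | CC(OC)(OC)N(C)C | starting material
6 | 1-(dimethylamino)vinyl ether of 4 (ketene N,O-acetal) | C=C(N(C)C)O[C@@H]1CCCC(C)=C1CC=C(C)C | intermediate
7 | 2-[(1R)-1-methyl-2-(3-methylbut-2-en-1-yl)cyclohex-2-en-1-yl]-N,N-dimethylacetamide | CN(C)C(=O)C[C@@]1(C)CCCC=C1CC=C(C)C | intermediate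
8 | 2-[(1R)-1-methyl-2-(3-methylbut-2-en-1-yl)cyclohex-2-en-1-yl]acetaldehyde | O=CC[C@@]1(C)CCCC=C1CC=C(C)C | intermediate
9 | 15-nor-eudesma-4,11-dien-8α-ol | C1=C2C[C@H](C(C)=C)[C@@H](O)C[C@@]2(C)CCC1 | intermediate
10 | 8α-(tert-butyldimethylsilyloxy)-15-nor-eudesma-4,11-diene | C1=C2C[C@H](C(C)=C)[C@@H](O[Si](C)(C)C(C)(C)C)C[C@@]2(C)CCC1 | intermediate
11 | 8α-(tert-butyldimethylsilyloxy)-15-nor-eudesma-4,11-dien-3-one | O=C1C=C2C[C@H](C(C)=C)[C@@H](O[Si](C)(C)C(C)(C)C)C[C@@]2(C)CC1 | intermediate
12 | formaldehyde | C=O | starting material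
13 | thiophenol | Sc1ccccc1 | starting material
14 | 8α-(tert-butyldimethylsilyloxy)-15-(phenylsulfanyl)eudesma-4,11-dien-3-one | O=C1C(CSc3ccccc3)=C2C[C@H](C(C)=C)[C@@H](O[Si](C)(C)C(C)(C)C)C[C@@]2(C)CC1 | intermediate
15 | lithium 8α-(tert-butyldimethylsilyloxy)-5αH-eudesma-3,11-dien-3-olate | [Li+].[O-]C1=C(C)[C@@H]2C[C@H](C(C)=C)[C@@H](O[Si](C)(C)C(C)(C)C)C[C@@]2(C)CC1 | intermediate
16 | 8α-(tert-butyldimethylsilyloxy)-3-(trimethylsilyloxy)-5αH-eudesma-3,11-diene | C[Si](C)(C)OC1=C(C)[C@@H]2C[C@H](C(C)=C)[C@@H](O[Si](C)(C)C(C)(C)C)C[C@@]2(C)CC1 | intermediate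
17 | 8α-(tert-butyldimethylsilyloxy)-3α,4α-epoxy-3β-(trimethylsilyloxy)-5αH-eudesm-11-ene | C[Si](C)(C)O[C@@]14O[C@@]4(C)[C@@H]2C[C@H](C(C)=C)[C@@H](O[Si](C)(C)C(C)(C)C)C[C@@]2(C)CC1 | intermediate
18 | 8α-(tert-butyldimethylsilyloxy)-4α-(trimethylsilyloxy)-5αH-eudesm-11-en-3-one | O=C1[C@@](C)(O[Si](C)(C)C)[C@@H]2C[C@H](C(C)=C)[C@@H](O[Si](C)(C)C(C)(C)C)C[C@@]2(C)CC1 | intermediate
19 | 8α-(tert-butyldimethylsilyloxy)-4α-hydroxy-5αH-eudesm-11-en-3-one | O=C1[C@@](C)(O)[C@@H]2C[C@H](C(C)=C)[C@@H](O[Si](C)(C)C(C)(C)C)C[C@@]2(C)CC1 | intermediate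
20 | 8α-(tert-butyldimethylsilyloxy)-5αH-eudesm-11-ene-3β,4α-diol | O[C@@H]1[C@@](C)(O)[C@@H]2C[C@H](C(C)=C)[C@@H](O[Si](C)(C)C(C)(C)C)C[C@@]2(C)CC1 | intermediate
21 | (R)-2-methylbutanoic acid | CC[C@@H](C)C(O)=O | starting material
22 | 8α-(tert-butyldimethylsilyloxy)-4α-hydroxy-5αH-eudesm-11-en-3β-yl (2R)-2-methylbutanoate | CC[C@@H](C)C(=O)O[C@@H]1[C@@](C)(O)[C@@H]2C[C@H](C(C)=C)[C@@H](O[Si](C)(C)C(C)(C)C)C[C@@]2(C)CC1 | intermediate
23 | acetic anhydride | CC(=O)OC(C)=O | starting material
24 | 4α-acetoxy-8α-(tert-butyldimethylsilyloxy)-5αH-eudesm-11-en-3β-yl (2R)-2-methylbutanoate | CC[C@@H](C)C(=O)O[C@@H]1[C@@](C)(OC(C)=O)[C@@H]2C[C@H](C(C)=C)[C@@H](O[Si](C)(C)C(C)(C)C)C[C@@]2(C)CC1 | intermediate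
25 | 4α-acetoxy-8α-hydroxy-5αH-eudesm-11-en-3β-yl (2R)-2-methylbutanoate | CC[C@@H](C)C(=O)O[C@@H]1[C@@](C)(OC(C)=O)[C@@H]2C[C@H](C(C)=C)[C@@H](O)C[C@@]2(C)CC1 | intermediate
26 | 4α-acetoxy-8-oxo-5αH,7αH-eudesm-11-en-3β-yl (2R)-2-methylbutanoate | CC[C@@H](C)C(=O)O[C@@H]1[C@@](C)(OC(C)=O)[C@@H]2C[C@H](C(C)=C)C(=O)C[C@@]2(C)CC1 | intermediate
27 | 4α-acetoxy-8-oxo-5αH-eudesm-7(11)-en-3β-yl (2R)-2-methylbutanoate (CNP0111007.1) | CC[C@@H](C)C(=O)O[C@H]1CC[C@]2(C)CC(=O)C(=C(C)C)C[C@H]2[C@]1(C)OC(C)=O | target

Total step count: 16. Longest linear sequence: 16 steps (from 1).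

**Steps most likely to fail**

Step 7. The oxidant may attack the wrong allylic site (C6, or C7 and C12 next to the isopropenyl group), or it may over-oxidise. The fallback sets out from 10. Dye-sensitised photo-oxygenation (O2, 5,10,15,20-tetraphenylporphyrin, light, CH2Cl2, 0 °C; Schenck ene reaction) should engage the trisubstituted C4=C5 alkene from the α face. On that face only the C3 hydrogen is axial and aligned, so the expected product is 8α-(tert-butyldimethylsilyloxy)-5α-hydroperoxy-15-nor-eudesma-3,11-diene F1. PPh3 reduces it to the tertiary allylic alcohol 8α-(tert-butyldimethylsilyloxy)-15-nor-eudesma-3,11-dien-5α-ol F2. Pyridinium chlorochromate, [C5H5NH][CrO3Cl], in CH2Cl2 then effects the Babler–Dauben oxidative transposition: the chromate ester shifts from O–C5 to C3 and is oxidised there. The detour comes back to the route at 11.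

Step 13. The tertiary hydroxyl may be acylated so slowly that migration of the C3 acyl group or elimination overtakes it. The fallback sets out from 19 and changes the order of events. The hydroxyl is acetylated while C3 is still a ketone, so no neighbouring ester can migrate (Ac2O, 4-dimethylaminopyridine, Et3N), giving 4α-acetoxy-8α-(tert-butyldimethylsilyloxy)-5αH-eudesm-11-en-3-one F3. Zn(BH4)2 in Et2O at −20 °C, a neutral hydride source chosen to hold back an acetyl shift, gives 4α-acetoxy-8α-(tert-butyldimethylsilyloxy)-5αH-eudesm-11-en-3β-ol F4. Immediate Steglich esterification with 21 comes back to the route at 24.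

Step 10. Epoxidation of the isopropenyl alkene may compete, and the enol ether may hydrolyse before it is oxidised. The fallback sets out from 16. MeLi in THF at 0 °C cleaves the O–Si bond and regenerates lithium enolate 15. This is hydroxylated at C4 from the α face by 2-(phenylsulfonyl)-3-phenyloxaziridine at −78 °C, an enolate hydroxylation with an oxygen donor that does not react with unactivated alkenes. The detour comes back to the route at 19 and makes no compound outside the list (F0).

**Further compounds**
F1 | step 7 | 8α-(tert-butyldimethylsilyloxy)-5α-hydroperoxy-15-nor-eudesma-3,11-diene | C1=C[C@]2(OO)C[C@H](C(C)=C)[C@@H](O[Si](C)(C)C(C)(C)C)C[C@@]2(C)CC1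
F2 | step 7 | 8α-(tert-butyldimethylsilyloxy)-15-nor-eudesma-3,11-dien-5α-ol | C1=C[C@]2(O)C[C@H](C(C)=C)[C@@H](O[Si](C)(C)C(C)(C)C)C[C@@]2(C)CC1
F3 | step 13 | 4α-acetoxy-8α-(tert-butyldimethylsilyloxy)-5αH-eudesm-11-en-3-one | O=C1[C@@](C)(OC(C)=O)[C@@H]2C[C@H](C(C)=C)[C@@H](O[Si](C)(C)C(C)(C)C)C[C@@]2(C)CC1
F4 | step 13 | 4α-acetoxy-8α-(tert-butyldimethylsilyloxy)-5αH-eudesm-11-en-3β-ol | O[C@@H]1[C@@](C)(OC(C)=O)[C@@H]2C[C@H](C(C)=C)[C@@H](O[Si](C)(C)C(C)(C)C)C[C@@]2(C)CC1
F0 | step 10 | none | none
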